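The ratio of second to first end groups in the recipe, 0.900, opened the meeting on these vessels.

| flask | first end groups | second end groups | third end groups | remark | time |
|---|---|---|---|---|---|
| amber | 10 mM | 9 mM | 10 mM | run made earlier |  |
| violet | 10 mM | 13 mM | 10 mM | run made earlier |  |
| ochre | 10 mM | 20 mM | 10 mM | run made earlier |  |
| south | 10 mM | 9.00 mM | 10.0 mM | one stirred flow tank at steady state, fed with the mixture as stated, mean residence time 8.0 d |  |
| north-west | 10 mM (fed, over 6.40 d) | 9.00 mM | 10.0 mM | all but first end groups at the start; first end groups goes in evenly over 6.40 d, the run ends at 8.0 d | 8.0 d |
| north | 10 mM | 9.00 mM | 10.0 mM | everything together in a closed stirred flask, run for 8.0 d | 8.0 d |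
| north-east | 10 mM | 9.00 mM | 10.0 mM (fed, over 6.40 d) | all but third end groups at the start; third end groups goes in evenly over 6.40 d, the run ends at 8.0 d | 8.0 d |

| run | time / d | links / % |
|---|---|---|
| amber | 0.417 | 53.3 |
| amber | 1.25 | 53.0 |
| amber | 2.50 | 53.5 |
| amber | 3.00 | 53.0 |
| amber | 5.00 | 53.1 |
| amber | 6.00 | 53.6 |
| amber | 8.00 | 53.1 |
| violet | 0.500 | 74.7 |
| violet | 0.833 | 74.3 |
| violet | 1.25 | 74.5 |
| violet | 1.67 | 74.2 |
| violet | 3.00 | 74.5 |
| violet | 4.00 | 74.4 |
| violet | 6.00 | 74.2 |
| ochre | 0.833 | 99.4 |
| ochre | 1.67 | 99.5 |
| ochre | 3.00 | 100.2 |
| ochre | 4.00 | 100.3 |
| ochre | 5.00 | 100.1 |
| ochre | 6.00 | 99.8 |

(readings scatter by 0.3 percentage points)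

- the set-up with the highest amount of links at the outlet or at the end, in percent of the first end groups put in ("none" if the first two lie within 2 percentage points) (south / north-west / north / north-east / none)
- amount of links at the outlet or at the end, in percent of the first end groups put in, south
- amount of links at the outlet or at the end, in percent of the first end groups put in, north-west
- amount of links at the outlet or at the end, in percent of the first end groups put in, north
- amount of links at the outlet or at the end, in percent of the first end groups put in, north-east

- the stated concentrations are those of everything mixed, before any reaction; amounts are the same in each set-up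
- the feed brings no volume worth counting
- the earlier runs were made in a closed, stirred flask

One colleague reported that the amber run reads 53.3% at 0.417 d and 53.1% at 8.00 d, a difference of 0.2 percentage points with a scatter of 0.3 points, so the links read in the amber run show no change beyond the scatter after its first sample.

A second colleague proposed to assume that the second end groups are shared out between first and third end groups, each step being first order in both partners. What the first end groups did not take, the third took, so the amber and violet runs can each be read as one number. The amber reading gives a selectivity factor of 0.608, the logarithm of the fraction of third end groups left over the logarithm of the fraction of first end groups left. The violet reading gives 0.603.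

I then committed myself as follows. North repeats the amber recipe, so it should read about 53.1%. North-east should approach 90.0% from below, since first end groups meet the second end groups before much third arrives, and north-west should stand near zero. For the south tank, the fractions left are 1/(1+x) and 1/(1+0.608x), where x is the first end groups' rate times the mean stay. With equal charges, the two consumed fractions add up to 0.900, which gives x = 1.05 and 51.1% links.

The forecast, reasoning that “The plateau is reached by the first sample in every run, so the reaction is fast”, named north-east as best, with 51.2% for south, 3% for north-west, 53.2% for north and 88% for north-east.

The flasks gave 67.8% in south, 0.730% in north-west, 53.4% in north and 89.3% in north-east, so north-east is best.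

    first end groups + second end groups → links (k = 27.1 M⁻¹ min⁻¹)
    second end groups + third end groups → links of the second sort (k = 16.2 M⁻¹ min⁻¹)
    second end groups → decomposed reagent (k = 6.29 × 10⁻⁴ min⁻¹)
    2 third end groups → self-condensation product (k = 0.0898 M⁻¹ min⁻¹)

At the start of the north flask, third end groups went to links of the second sort 81 times as fast as to self-condensation product, and 0.608 applied to its links gives 3.71 mM of links of the second sort against 3.65 mM found, while in the neighbouring flask with 15 mM of second end groups it gives 6.68 mM against 6.59 mM. In the south tank, the mean stay of 8.0 d stands against a first half-life of third end groups by self-condensation, at 10.0 mM, of 0.387 d, and the tank gave 67.8% links, 17 points above my 51.1%.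

Readings and results were computed with constants of no real substance; scatter was added.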